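**Retrosynthetic overview**

1. The target is 6β-acetoxy-9α-hydroxylabd-13-en-16,15-olide. The butenolide is cut at C12–C13 (B-alkyl Suzuki–Miyaura coupling of a 9β-vinyl carbinol with 3-bromofuran-2(5H)-one). The carbinol goes back through the 9α,11-epoxide and the exocyclic alkene to a C9 ketone, and the 6β-acetate to a C6 ketone.
2. Enabling feature: ring B (C5–C10) carries its two oxygens at C6 and C9 in a 1,4-relationship, and ring A (C1–C4, quaternary C4) links C10 to C5. Ring B is therefore the cyclohexene of a [4+2] addition between the 2-silyloxydiene C7=C8(CH3)–C9(OSi)=C10(CH3) and the acceptor alkene C5=C6–CHO, with matched polarity (C10 nucleophilic, C5 electrophilic).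
3. Key disconnection: C6–C7 and C5–C10 together, by a catalytic enantioselective intramolecular Diels–Alder reaction of an acyclic, achiral trienal. The formyl carbon on C6 is then excised oxidatively to give the C6 ketone.
4. The trienal is assembled in six steps from isobutyronitrile, 1,3-dibromopropane, N-propionylmorpholine and isopropenylmagnesium bromide.
5. Ring order: rings A and B are formed together in step 7; the butenolide ring comes from furan-2(5H)-one and is attached last (step 15).

Key step: step 7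

Remark: labdane numbering is used for atoms (ring A = C1–C5 and C10, ring B = C5–C10, side chain C11–C16, C17 on C8, C18 and C19 on C4, C20 on C10); α is below and β above the plane of the decalin as usually drawn.

Assumption: the sense of induction in step 7 is taken from the formyl C–H···O pre-transition-state model of oxazaborolidinium catalysis, which assigns addition at the Cα-si face of the enal to the catalyst made from (R)-diphenylprolinol; both prolinol enantiomers are commercial.

**Route**

Step 1
Reactants: 1 isobutyronitrile; 2 1,3-dibromopropane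
Product: 3 5-bromo-2,2-dimethylpentanenitrile
Conditions: LiN(iPr)2 (1.05 equiv), THF, −78 °C; then added to 2 (3 equiv), −78 °C to rt
Reagents that add atoms: none
Why: SN2 alkylation of the lithiated tertiary nitrile, in which the excess of dibromide suppresses double alkylation and no stereocentre is formed.

Step 2
Reactants: 4 1-(morpholin-4-yl)propan-1-one; 3 5-bromo-2,2-dimethylpentanenitrile
Product: 5 rac-2,2,6-trimethyl-7-(morpholin-4-yl)-7-oxoheptanenitrile
Conditions: LiN(iPr)2 (1.1 equiv), THF, −78 °C; then 3, DMPU, −78 °C to rt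
Reagents that add atoms: none
Why: Alkylation of a tertiary amide enolate with a primary bromide; the nitrile has no α-hydrogen and is hindered, and the new centre (later C10) may be racemic because it becomes sp2 in step 4.

Step 3
Reactants: 5 rac-2,2,6-trimethyl-7-(morpholin-4-yl)-7-oxoheptanenitrile; 6 isopropenylmagnesium bromide
Product: 7 rac-2,2,6,8-tetramethyl-7-oxonon-8-enenitrile
Conditions: 6 (2 equiv), THF, 0 °C to rt; inverse quench into cold 1 M HCl
Reagents that add atoms: none
Why: Grignard acylation of a morpholine amide (Weinreb-type ketone synthesis), in which the tetrahedral magnesium adduct survives until work-up so that the enone is not attacked, while the hindered tertiary nitrile is inert at this temperature.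

Step 4
Reactants: 7 rac-2,2,6,8-tetramethyl-7-oxonon-8-enenitrile
Product: 8 (6Z)-2,2,6,8-tetramethyl-7-[(triisopropylsilyl)oxy]nona-6,8-dienenitrile
Conditions: iPr3SiOTf (1.3 equiv), Et3N (2.5 equiv), CH2Cl2, 0 °C to 40 °C; chromatography on Et3N-deactivated silica
Reagents that add atoms: triisopropylsilyl trifluoromethanesulfonate, CC(C)[Si](C(C)C)(C(C)C)OS(=O)(=O)C(F)(F)F
Why: Soft enolisation and O-silylation at the only enolisable position; the (Z) isomer (chain cis to oxygen, methyl cis to the isopropenyl group) is expected to be favoured because it puts the smaller group against the isopropenyl group, and the minor (E) isomer is removed.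

Step 5
Reactants: 8 (6Z)-2,2,6,8-tetramethyl-7-[(triisopropylsilyl)oxy]nona-6,8-dienenitrile
Product: 10 (6Z)-2,2,6,8-tetramethyl-7-[(triisopropylsilyl)oxy]nona-6,8-dienal, via N-aluminio aldimine 9 (not isolated)
Conditions: iBu2AlH (1.2 equiv), toluene, −78 °C; then aq. potassium sodium tartrate, 0 °C
Reagents that add atoms: water, O
Why: Partial hydride reduction of the nitrile stops at the N-aluminio imine, which is hydrolysed to the aldehyde on near-neutral work-up, and the silyl dienol ether does not react with the hydride.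

Step 6
Reactants: 10 (6Z)-2,2,6,8-tetramethyl-7-[(triisopropylsilyl)oxy]nona-6,8-dienal
Product: 12 (2E,8Z)-4,4,8,10-tetramethyl-9-[(triisopropylsilyl)oxy]undeca-2,8,10-trienal, via N-cyclohexyl azadiene 11 (not isolated)
Conditions: diethyl [(E)-2-(cyclohexylamino)ethenyl]phosphonate, NaH, THF, 0 °C to rt; then aq. oxalic acid, hexane, 0 °C, short contact
Reagents that add atoms: diethyl [(E)-2-(cyclohexylamino)ethenyl]phosphonate, CCOP(=O)(OCC)/C=C/NC1CCCCC1; water, O
Why: Horner–Wadsworth–Emmons formyl olefination gives the (E)-unsaturated imine, which mild acid hydrolyses to the (E)-enal without heating, so that no uncatalysed cycloaddition can start.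

Step 7
Reactants: 12 (2E,8Z)-4,4,8,10-tetramethyl-9-[(triisopropylsilyl)oxy]undeca-2,8,10-trienal
Product: 13 (1S,4aS,8aS)-3,4a,8,8-tetramethyl-4-[(triisopropylsilyl)oxy]-1,2,4a,5,6,7,8,8a-octahydronaphthalene-1-carbaldehyde
Conditions: (R)-B-(o-tolyl)oxazaborolidine from (R)-α,α-diphenylprolinol (20 mol %), Tf2NH (17 mol %), CH2Cl2, −78 °C to −40 °C; Et3N quench
Reagents that add atoms: none
Why: The boron-bound (E)-enal undergoes an asynchronous endo [4+2] cycloaddition with the tethered 2-silyloxydiene, C10 (the nucleophilic enol-ether carbon) bonding to the enal β-carbon C5 slightly ahead of C7 bonding to C6; the closest known reaction type is the oxazaborolidinium-catalysed enantioselective Diels–Alder reaction, established intramolecularly for trienals and intermolecularly for 2-(triisopropylsilyloxy)buta-1,3-diene. Ring A closes as the six-membered ring of the four-carbon tether (C1–C4) through the C5–C10 bond and ring B is the cyclohexene formed by both new bonds in a suprafacial [4+2] closure, the formyl-endo transition state of an (E)-dienophile giving the trans ring fusion. C10 (quaternary, methyl β) and C5 (H α) are set relative to each other by the (Z)-enol ether geometry (methyl on the inside of the diene) and the endo mode, C6 (formyl α, cis to H-5) follows from the (E)-alkene and is erased in step 8, and the new C8=C9 silyl enol ether carries the C9 oxygen. The absolute sense comes from the catalyst, which binds the s-trans enal through boron and a formyl C–H···O contact and covers the Cα-re face with a phenyl group, so that the diene adds to the Cα-si face. The step needs regio-, endo- and face selectivity: the regiochemistry is fixed by the tether and matched by the polarity of both partners, the endo mode is favoured by the Lewis acid, the face is set by the catalyst, and the quaternary C4 (no γ-hydrogen, Thorpe–Ingold effect) keeps the enal from enolising and favours ring closure. A cis-fused (exo) adduct would be a diastereomer and is removed by chromatography before step 8.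

Step 8
Reactants: 13 (1S,4aS,8aS)-3,4a,8,8-tetramethyl-4-[(triisopropylsilyl)oxy]-1,2,4a,5,6,7,8,8a-octahydronaphthalene-1-carbaldehyde
Product: 14 (4aS,8aS)-3,4a,8,8-tetramethyl-4-[(triisopropylsilyl)oxy]-4a,5,6,7,8,8a-hexahydronaphthalen-1(2H)-one
Conditions: Cu(OAc)2 (10 mol %), 2,2'-bipyridine (10 mol %), DABCO (1 equiv), O2 (1 atm), DMF, 40 °C
Reagents that add atoms: dioxygen, O=O
Why: Copper-catalysed aerobic deformylation of an α-branched aldehyde, in which the copper enolate takes up O2 at C6 and the α-hydroperoxy aldehyde fragments to the ketone and formic acid, removing the activating carbon and making C6 sp2.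

Step 9
Reactants: 14 (4aS,8aS)-3,4a,8,8-tetramethyl-4-[(triisopropylsilyl)oxy]-4a,5,6,7,8,8a-hexahydronaphthalen-1(2H)-one
Product: 16 (2R,4R,4aS,8aS)-4-hydroxy-2,5,5,8a-tetramethyloctahydronaphthalen-1(2H)-one, via 6β-hydroxy silyl enol ether 15 (not isolated)
Conditions: NaBH4, MeOH/THF, 0 °C; then 2 M HCl, THF, rt to 40 °C
Reagents that add atoms: none
Why: Hydride reduction then acid hydrolysis of the silyl enol ether: hydride should reach C6 only from the α face because the β face is covered by the syn-axial methyl groups on C10 and C4 (giving 6β-OH), and ketonisation under equilibrating conditions should leave the C8 methyl equatorial (α), since an 8β-methyl would be syn-axial to the C10 methyl and the 6β-OH.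

Step 10
Reactants: 16 (2R,4R,4aS,8aS)-4-hydroxy-2,5,5,8a-tetramethyloctahydronaphthalen-1(2H)-one
Product: 17 (1R,3R,4aS,8aS)-3,4a,8,8-tetramethyl-4-methylidenedecahydronaphthalen-1-ol
Conditions: Ph3PCH3Br (4 equiv), KOtBu (3.8 equiv), toluene, 100 °C
Reagents that add atoms: methyltriphenylphosphonium bromide, C[P+](c1ccccc1)(c1ccccc1)c1ccccc1.[Br-]
Why: Wittig methylenation under the high-temperature conditions used for hindered ketones; the 6β-OH is carried as its alkoxide and C8 keeps its thermodynamically preferred α-methyl configuration.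

Step 11
Reactants: 17 (1R,3R,4aS,8aS)-3,4a,8,8-tetramethyl-4-methylidenedecahydronaphthalen-1-ol
Product: 18 (5S,6R,8R,9R,10S)-9α,11-epoxy-12,13,14,15,16-pentanorlabdan-6β-ol
Conditions: mCPBA (1.2 equiv), NaHCO3, CH2Cl2, 0 °C
Reagents that add atoms: 3-chloroperoxybenzoic acid, OOC(=O)c1cccc(Cl)c1
Why: Prilezhaev epoxidation, in which the peracid should approach the exocyclic alkene from the α face, anti to the axial C10 methyl on the neighbouring carbon, putting the oxygen on C9 α and C11 β (equatorial).

Step 12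
Reactants: 18 (5S,6R,8R,9R,10S)-9α,11-epoxy-12,13,14,15,16-pentanorlabdan-6β-ol
Product: 19 (1R,3R,4R,4aS,8aS)-4-ethenyl-3,4a,8,8-tetramethyldecahydronaphthalene-1,4-diol
Conditions: Me3SI (5 equiv), n-BuLi (4.8 equiv), THF, −10 °C; then 18, −10 °C to rt
Reagents that add atoms: trimethylsulfonium iodide, C[S+](C)C.[I-]
Why: Epoxide-to-allylic-alcohol homologation with dimethylsulfonium methylide: the ylide opens the epoxide at the CH2 terminus (SN2) and the γ-oxido sulfonium salt loses dimethyl sulfide by ylide-mediated β-elimination, so C9 keeps its configuration (9α-OH, 9β-vinyl).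

Step 13
Reactants: 19 (1R,3R,4R,4aS,8aS)-4-ethenyl-3,4a,8,8-tetramethyldecahydronaphthalene-1,4-diol
Product: 20 (1R,3R,4R,4aS,8aS)-4-ethenyl-4-hydroxy-3,4a,8,8-tetramethyldecahydronaphthalen-1-yl acetate
Conditions: Ac2O, DMAP, Et3N, CH2Cl2, rt to 40 °C
Reagents that add atoms: acetic anhydride, CC(=O)OC(C)=O
Why: DMAP-catalysed acylation should acetylate the secondary 6β-OH while the tertiary, doubly neopentyl 9α-OH does not react.

Step 14
Reactants: 21 furan-2(5H)-one
Product: 23 3-bromofuran-2(5H)-one, via dibromolactone 22 (not isolated)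
Conditions: Br2, CH2Cl2, 0 °C; then Et3N, 0 °C
Reagents that add atoms: bromine, BrBr
Why: Bromine addition to the butenolide alkene followed by dehydrobromination (loss of the acidic α-hydrogen and the β-bromide) gives the α-bromobutenolide.

Step 15
Reactants: 20 (1R,3R,4R,4aS,8aS)-4-ethenyl-4-hydroxy-3,4a,8,8-tetramethyldecahydronaphthalen-1-yl acetate; 23 3-bromofuran-2(5H)-one
Product: 25 (5S,6R,8R,9R,10S)-6β-acetoxy-9α-hydroxylabd-13-en-16,15-olide, via B-alkyl-9-BBN adduct 24 (not isolated)
Conditions: 9-BBN dimer (1.5 equiv), THF, 0 °C to rt; then 23, PdCl2(dppf) (5 mol %), AsPh3, Cs2CO3, DMF/H2O, rt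
Reagents that add atoms: none
Why: Anti-Markovnikov hydroboration of the vinyl group places boron on C12, and B-alkyl Suzuki–Miyaura coupling with the α-bromobutenolide forms C12–C13 at room temperature, where the hindered acetate and the butenolide should survive; no stereocentre is touched.

**Compound list**

1 | isobutyronitrile | CC(C)C#N | starting material
2 | 1,3-dibromopropane | BrCCCBr | starting material
3 | 5-bromo-2,2-dimethylpentanenitrile | CC(C)(CCCBr)C#N | intermediate
4 | 1-(morpholin-4-yl)propan-1-one | CCC(=O)N1CCOCC1 | starting material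
5 | rac-2,2,6-trimethyl-7-(morpholin-4-yl)-7-oxoheptanenitrile | CC(CCCC(C)(C)C#N)C(=O)N1CCOCC1 | intermediate
6 | isopropenylmagnesium bromide | CC(=C)[Mg]Br | starting material
7 | rac-2,2,6,8-tetramethyl-7-oxonon-8-enenitrile | CC(=C)C(=O)C(C)CCCC(C)(C)C#N | intermediate
8 | (6Z)-2,2,6,8-tetramethyl-7-[(triisopropylsilyl)oxy]nona-6,8-dienenitrile | CC(=C)/C(O[Si](C(C)C)(C(C)C)C(C)C)=C(\C)CCCC(C)(C)C#N | intermediate
9 | N-(diisobutylalumanyl) aldimine of 10 | CC(=C)/C(O[Si](C(C)C)(C(C)C)C(C)C)=C(\C)CCCC(C)(C)C=N[Al](CC(C)C)CC(C)C | intermediate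
10 | (6Z)-2,2,6,8-tetramethyl-7-[(triisopropylsilyl)oxy]nona-6,8-dienal | CC(=C)/C(O[Si](C(C)C)(C(C)C)C(C)C)=C(\C)CCCC(C)(C)C=O | intermediate
11 | (1E,2E,8Z)-N-cyclohexyl-4,4,8,10-tetramethyl-9-[(triisopropylsilyl)oxy]undeca-2,8,10-trien-1-imine | CC(=C)/C(O[Si](C(C)C)(C(C)C)C(C)C)=C(\C)CCCC(C)(C)/C=C/C=N/C1CCCCC1 | intermediate
12 | (2E,8Z)-4,4,8,10-tetramethyl-9-[(triisopropylsilyl)oxy]undeca-2,8,10-trienal | CC(=C)/C(O[Si](C(C)C)(C(C)C)C(C)C)=C(\C)CCCC(C)(C)/C=C/C=O | intermediate
13 | (1S,4aS,8aS)-3,4a,8,8-tetramethyl-4-[(triisopropylsilyl)oxy]-1,2,4a,5,6,7,8,8a-octahydronaphthalene-1-carbaldehyde (6α-CHO, 5α-H, 10β-CH3) | O=C[C@H]1CC(C)=C(O[Si](C(C)C)(C(C)C)C(C)C)[C@@]2(C)CCCC(C)(C)[C@H]12 | intermediate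
14 | (4aS,8aS)-3,4a,8,8-tetramethyl-4-[(triisopropylsilyl)oxy]-4a,5,6,7,8,8a-hexahydronaphthalen-1(2H)-one | O=C1CC(C)=C(O[Si](C(C)C)(C(C)C)C(C)C)[C@@]2(C)CCCC(C)(C)[C@H]12 | intermediate
15 | (1R,4aS,8aS)-3,4a,8,8-tetramethyl-4-[(triisopropylsilyl)oxy]-1,2,4a,5,6,7,8,8a-octahydronaphthalen-1-ol (6β-OH) | O[C@@H]1CC(C)=C(O[Si](C(C)C)(C(C)C)C(C)C)[C@@]2(C)CCCC(C)(C)[C@H]12 | intermediate
16 | (2R,4R,4aS,8aS)-4-hydroxy-2,5,5,8a-tetramethyloctahydronaphthalen-1(2H)-one (6β-OH, 8α-CH3, C9 ketone) | O[C@@H]1C[C@@H](C)C(=O)[C@@]2(C)CCCC(C)(C)[C@H]12 | intermediate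
17 | (1R,3R,4aS,8aS)-3,4a,8,8-tetramethyl-4-methylidenedecahydronaphthalen-1-ol | O[C@@H]1C[C@@H](C)C(=C)[C@@]2(C)CCCC(C)(C)[C@H]12 | intermediate
18 | (5S,6R,8R,9R,10S)-9α,11-epoxy-12,13,14,15,16-pentanorlabdan-6β-ol (spiro-epoxide, oxygen α on C9) | O[C@@H]1C[C@@H](C)[C@]3(CO3)[C@@]2(C)CCCC(C)(C)[C@H]12 | intermediate
19 | (1R,3R,4R,4aS,8aS)-4-ethenyl-3,4a,8,8-tetramethyldecahydronaphthalene-1,4-diol (6β-OH, 9α-OH, 9β-vinyl) | O[C@@H]1C[C@@H](C)[C@](O)(C=C)[C@@]2(C)CCCC(C)(C)[C@H]12 | intermediate
20 | (1R,3R,4R,4aS,8aS)-4-ethenyl-4-hydroxy-3,4a,8,8-tetramethyldecahydronaphthalen-1-yl acetate | CC(=O)O[C@@H]1C[C@@H](C)[C@](O)(C=C)[C@@]2(C)CCCC(C)(C)[C@H]12 | intermediate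
21 | furan-2(5H)-one | O=C1OCC=C1 | starting material
22 | rac-trans-3,4-dibromodihydrofuran-2(3H)-one | O=C1OCC(Br)C1Br | intermediate
23 | 3-bromofuran-2(5H)-one | O=C1OCC=C1Br | intermediate
24 | (5S,6R,8R,9R,10S)-12-(9-borabicyclo[3.3.1]nonan-9-yl)-9α-hydroxy-13,14,15,16-tetranorlabdan-6β-yl acetate | CC(=O)O[C@@H]1C[C@@H](C)[C@](O)(CCB3C4CCCC3CCC4)[C@@]2(C)CCCC(C)(C)[C@H]12 | intermediate
25 | (5S,6R,8R,9R,10S)-6β-acetoxy-9α-hydroxylabd-13-en-16,15-olide | CC(=O)O[C@@H]1C[C@@H](C)[C@](O)(CCC2=CCOC2=O)[C@@]2(C)CCCC(C)(C)[C@H]12 | target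

**Step count and risks**

Total number of steps: 15 (14 in the main line and 1 for the bromobutenolide). Longest linear sequence: 14 steps (steps 1–13 and 15, from isobutyronitrile).

Risk 1 (step 7). The electron-rich silyl dienol ether may lose its silyl group by protonation from the acidic catalyst, or the reaction may take an open-chain Mukaiyama–Michael course that erodes endo and face control. The fallback replaces the catalyst by a stoichiometric auxiliary. It sets out from aldehyde 10: Horner–Wadsworth–Emmons reaction with (S)-4-benzyl-3-[(diethoxyphosphoryl)acetyl]-1,3-oxazolidin-2-one (LiCl, iPr2NEt, MeCN, rt) should give the (E)-trienimide (S)-4-benzyl-3-[(2E,8Z)-4,4,8,10-tetramethyl-9-[(triisopropylsilyl)oxy]undeca-2,8,10-trienoyl]-1,3-oxazolidin-2-one F1. Me2AlCl (1.5 equiv, CH2Cl2, −30 °C) then promotes the auxiliary-controlled endo intramolecular Diels–Alder reaction through the chelated s-cis imide, whose benzyl group covers the Cα-re face, to the cycloadduct imide F2. LiBH4 (Et2O, 1 equiv MeOH, 0 °C) releases the auxiliary and gives the primary alcohol [(1S,4aS,8aS)-3,4a,8,8-tetramethyl-4-[(triisopropylsilyl)oxy]-1,2,4a,5,6,7,8,8a-octahydronaphthalen-1-yl]methanol F3, and Dess–Martin periodinane with NaHCO3 oxidises it to aldehyde 13, where the route is rejoined.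

Risk 2 (step 8). Under the copper and oxygen conditions the doubly activated C7 methylene (α to the new ketone and allylic to the enol ether) may be over-oxidised, or the silyl enol ether itself may be attacked. The fallback sets out from aldehyde 13: condensation with morpholine (4 Å molecular sieves, benzene, rt) gives the enamine 4-{[(4aS,8aR)-3,4a,8,8-tetramethyl-4-[(triisopropylsilyl)oxy]-4a,5,6,7,8,8a-hexahydronaphthalen-1(2H)-ylidene]methyl}morpholine F4. Sensitised photooxygenation (O2, tetraphenylporphyrin, visible light, CH2Cl2, −78 °C) adds singlet oxygen to the enamine double bond, and the dioxetane cleaves to ketone 14. The enamine should react far faster than the silyl enol ether, and no base or metal is present.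

Risk 3 (step 12). The neopentyl-type CH2 terminus of the epoxide may open too slowly for the thermally labile ylide, and the 6β-alkoxide may attack the epoxide across the ring. The fallback avoids epoxide opening altogether and sets out from alkene 17: OsO4 (cat.) with NMO in acetone/H2O should dihydroxylate from the α face, away from the C10 methyl, to (5S,6R,8R,9R,10S)-12,13,14,15,16-pentanorlabdane-6β,9α,11-triol F5. TEMPO with PhI(OAc)2 (CH2Cl2, rt) oxidises only the primary alcohol to (5S,6R,8R,9R,10S)-6β,9α-dihydroxy-12,13,14,15,16-pentanorlabdan-11-al F6. Wittig methylenation (Ph3PCH3Br, KOtBu, THF, −78 °C to 0 °C) of the aldehyde then gives diol 19.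

**Further compounds**

F1 | step 7 | (S)-4-benzyl-3-[(2E,8Z)-4,4,8,10-tetramethyl-9-[(triisopropylsilyl)oxy]undeca-2,8,10-trienoyl]-1,3-oxazolidin-2-one | CC(=C)/C(O[Si](C(C)C)(C(C)C)C(C)C)=C(\C)CCCC(C)(C)/C=C/C(=O)N1[C@@H](Cc2ccccc2)COC1=O
F2 | step 7 | (S)-4-benzyl-3-{[(1S,4aS,8aS)-3,4a,8,8-tetramethyl-4-[(triisopropylsilyl)oxy]-1,2,4a,5,6,7,8,8a-octahydronaphthalen-1-yl]carbonyl}-1,3-oxazolidin-2-one | O=C([C@H]1CC(C)=C(O[Si](C(C)C)(C(C)C)C(C)C)[C@@]2(C)CCCC(C)(C)[C@H]12)N1[C@@H](Cc2ccccc2)COC1=O
F3 | step 7 | [(1S,4aS,8aS)-3,4a,8,8-tetramethyl-4-[(triisopropylsilyl)oxy]-1,2,4a,5,6,7,8,8a-octahydronaphthalen-1-yl]methanol | OC[C@H]1CC(C)=C(O[Si](C(C)C)(C(C)C)C(C)C)[C@@]2(C)CCCC(C)(C)[C@H]12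
F4 | step 8 | 4-{[(4aS,8aR)-3,4a,8,8-tetramethyl-4-[(triisopropylsilyl)oxy]-4a,5,6,7,8,8a-hexahydronaphthalen-1(2H)-ylidene]methyl}morpholine | C(=C1CC(C)=C(O[Si](C(C)C)(C(C)C)C(C)C)[C@@]2(C)CCCC(C)(C)[C@H]12)N1CCOCC1
F5 | step 12 | (5S,6R,8R,9R,10S)-12,13,14,15,16-pentanorlabdane-6β,9α,11-triol | O[C@@H]1C[C@@H](C)[C@](O)(CO)[C@@]2(C)CCCC(C)(C)[C@H]12
F6 | step 12 | (5S,6R,8R,9R,10S)-6β,9α-dihydroxy-12,13,14,15,16-pentanorlabdan-11-al | O[C@@H]1C[C@@H](C)[C@](O)(C=O)[C@@]2(C)CCCC(C)(C)[C@H]12
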